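**Retrosynthetic overview**
1. Target 19 ⇐ triol acid 18 (acetylation of O14 and O15) ⇐ E-allylic alcohol 16 by the key step: a one-flask asymmetric anti-dihydroxylation that forms the C13–O and C14–O bonds and sets both side-chain stereocentres.
2. 16 ⇐ terminal alkyne acid 13 (methylalumination, then formaldehyde, bringing in C16 and C15); 13 ⇐ aldehyde 12 (aldehyde to acid).
3. Ring A (closed last) ⇐ exo Diels–Alder reaction of vinylcyclohexene 10 with methacrolein, setting C4 and C5.
4. 10 ⇐ ketone 7 (enol triflate, vinyl coupling); 7 ⇐ 2-methylcyclohex-2-enone by asymmetric conjugate methylation (C8) and enolate alkylation with butynyl triflate 2 (C9).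
5. Ring order: ring B is the starting cyclohexenone; ring A is formed by the cycloaddition.

Assumption: halimane numbering (ring carbons C1–C10, side chain C11–C16, acid carbon C18) is used for atom labels, and ligand and catalyst antipodes are fixed by the sense of induction stated in each step.

**Route**

Step 1
Reactants: 1 but-3-yn-1-ol
Product: 2 but-3-yn-1-yl trifluoromethanesulfonate
Conditions: Tf2O, pyridine, CH2Cl2, −78 to −20 °C; used cold after a short silica plug
Reagents that add atoms: trifluoromethanesulfonic anhydride, O=S(=O)(OS(=O)(=O)C(F)(F)F)C(F)(F)F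
Why: O-sulfonylation of a primary alcohol gives the homopropargylic triflate, an electrophile reactive enough to alkylate a hindered enolate at low temperature before elimination can compete.

Step 2
Reactants: 3 2-methylcyclohex-2-en-1-one
Product: 5 trimethyl{[(3R)-2,3-dimethylcyclohex-1-en-1-yl]oxy}silane, via dimethylaluminium enolate 4 (not isolated)
Conditions: Me3Al, Cu(OAc)2 (2 mol%), (R,S,S)-binaphthol-derived N,N-bis(1-phenylethyl)phosphoramidite (4 mol%; the antipode that gives the 3R product), Et2O, −30 °C; then TMSOTf, −30 to 0 °C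
Reagents that add atoms: trimethylaluminium, C[Al](C)C; trimethylsilyl trifluoromethanesulfonate, C[Si](C)(C)OS(=O)(=O)C(F)(F)F
Why: Copper-catalysed asymmetric conjugate addition transfers methyl to one enone face under ligand control and sets C8 as R, and O-silylation stores the regiodefined tetrasubstituted enolate.

Step 3
Reactants: 5 trimethyl{[(3R)-2,3-dimethylcyclohex-1-en-1-yl]oxy}silane, 2 but-3-yn-1-yl trifluoromethanesulfonate
Product: 7 (2S,3R)-2-(but-3-yn-1-yl)-2,3-dimethylcyclohexan-1-one, via lithium enolate 6 (not isolated)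
Conditions: MeLi (1.0 equiv), THF, 0 °C; then 2, THF–DMPU, −78 to −20 °C
Reagents that add atoms: none
Why: MeLi cleaves the silyl enol ether to the lithium enolate, and enolate alkylation by the primary triflate takes place anti to the neighbouring C8 methyl, which sets the quaternary C9 as S with the two methyls cis.

Step 4
Reactants: 7 (2S,3R)-2-(but-3-yn-1-yl)-2,3-dimethylcyclohexan-1-one
Product: 9 (5R,6S)-6-(but-3-yn-1-yl)-5,6-dimethylcyclohex-1-en-1-yl trifluoromethanesulfonate, via potassium enolate 8 (not isolated)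
Conditions: KN(SiMe3)2 (1.1 equiv), THF, −78 °C; PhNTf2, −78 to 0 °C
Reagents that add atoms: N-phenylbis(trifluoromethanesulfonimide), O=S(=O)(N(c1ccccc1)S(=O)(=O)C(F)(F)F)C(F)(F)F
Why: Enol triflate formation is regiospecific because only C5 carries enolisable hydrogens (C9 is quaternary), and the ketone C–H is more acidic than the alkyne C–H.

Step 5
Reactants: 9 (5R,6S)-6-(but-3-yn-1-yl)-5,6-dimethylcyclohex-1-en-1-yl trifluoromethanesulfonate
Product: 10 (5R,6S)-6-(but-3-yn-1-yl)-1-ethenyl-5,6-dimethylcyclohex-1-ene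
Conditions: tributyl(vinyl)stannane, Pd(PPh3)4 (5 mol%), LiCl (3 equiv), THF, 65 °C
Reagents that add atoms: tributyl(vinyl)stannane, C=C[Sn](CCCC)(CCCC)CCCC
Why: Stille cross-coupling of the alkenyl triflate installs the vinyl group under neutral conditions that leave the terminal alkyne and both stereocentres untouched.

Step 6
Reactants: 10 (5R,6S)-6-(but-3-yn-1-yl)-1-ethenyl-5,6-dimethylcyclohex-1-ene, 11 methacrolein
Product: 12 (1S,5S,6R,8aS)-5-(but-3-yn-1-yl)-1,5,6-trimethyl-1,2,3,5,6,7,8,8a-octahydronaphthalene-1-carbaldehyde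
Conditions: (S)-o-tolyl-oxazaborolidine from (S)-diphenylprolinol (20 mol%; the enantiomer that exposes the Re face of C2 of methacrolein), Tf2NH (18 mol%), CH2Cl2, −78 to −40 °C
Reagents that add atoms: none
Why: Catalytic asymmetric Diels–Alder reaction in which the aldehyde-bearing carbon bonds to the ring terminus C5 and the exo transition state on the Re face of methacrolein C2 sets C4 as S and C5 as S (new bond syn to the C9 methyl), the catalyst deciding the diene face because the two half-chair conformers of 10 are judged to give little intrinsic bias.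

Step 7
Reactants: 12 (1S,5S,6R,8aS)-5-(but-3-yn-1-yl)-1,5,6-trimethyl-1,2,3,5,6,7,8,8a-octahydronaphthalene-1-carbaldehyde
Product: 13 (1S,5S,6R,8aS)-5-(but-3-yn-1-yl)-1,5,6-trimethyl-1,2,3,5,6,7,8,8a-octahydronaphthalene-1-carboxylic acid
Conditions: NaClO2, NaH2PO4, 2-methyl-2-butene, t-BuOH–H2O, rt
Reagents that add atoms: sodium chlorite, [Na+].[O-]Cl=O
Why: Pinnick oxidation converts the non-enolisable neopentyl aldehyde to the acid while the scavenger protects the alkene and alkyne from hypochlorous acid.

Step 8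
Reactants: 13 (1S,5S,6R,8aS)-5-(but-3-yn-1-yl)-1,5,6-trimethyl-1,2,3,5,6,7,8,8a-octahydronaphthalene-1-carboxylic acid
Product: 16 (1S,5S,6R,8aS)-5-[(3E)-5-hydroxy-3-methylpent-3-en-1-yl]-1,5,6-trimethyl-1,2,3,5,6,7,8,8a-octahydronaphthalene-1-carboxylic acid, via alkenylalane 14 (not isolated), via aluminium alkoxide 15 (not isolated)
Conditions: Me3Al (4 equiv), Cp2ZrCl2 (0.5 equiv), CH2Cl2, 0 °C to rt; then (CH2O)n, THF, 0 °C to rt; aq. HCl work-up
Reagents that add atoms: trimethylaluminium, C[Al](C)C; formaldehyde (from paraformaldehyde), C=O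
Why: Negishi zirconium-catalysed syn-carboalumination puts methyl on C13 and aluminium on C14, and the E-alkenylalane adds to formaldehyde with retention of geometry, the acid being masked in the flask as its aluminium carboxylate.

Step 9
Reactants: 16 (1S,5S,6R,8aS)-5-[(3E)-5-hydroxy-3-methylpent-3-en-1-yl]-1,5,6-trimethyl-1,2,3,5,6,7,8,8a-octahydronaphthalene-1-carboxylic acid
Product: 18 (1S,5S,6R,8aS)-5-[(3R,4S)-3,4,5-trihydroxy-3-methylpentyl]-1,5,6-trimethyl-1,2,3,5,6,7,8,8a-octahydronaphthalene-1-carboxylic acid, via epoxy alcohol 17 (not isolated)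
Conditions: WO2(acac)2 (5 mol%), C2-symmetric cyclohexane-1,2-diamine-derived bis(hydroxamic acid) ligand (6 mol%; the antipode that gives (2S,3S)-2,3-epoxygeraniol from geraniol), 30% aq. H2O2 (2 equiv), NaCl (0.5 equiv), CH2Cl2, rt; then THF–H2O, 45 °C
Reagents that add atoms: hydrogen peroxide, OO; water, O
Why: Proposed new method: a one-flask catalyst-controlled anti-dihydroxylation in which the chiral dioxotungsten bis(hydroxamate) peroxo complex binds the C15 alkoxide and delivers oxygen to one face of the E-alkene (13S,14S epoxy alcohol 17), after which the same Lewis-acidic tungsten centre, chelated by O15 and the epoxide oxygen, activates the C13–O bond for backside attack of water at the tertiary carbon, so that syn oxygen transfer plus inversion at C13 gives the 13R,14S triol while the hindered ring alkene, which has no directing hydroxyl, stays intact; the closest known reaction types are tungsten/bis(hydroxamic acid) asymmetric epoxidation of allylic alcohols with H2O2, tungsten-catalysed C3-selective opening of 2,3-epoxy alcohols and molybdenum-catalysed hydroxyl-directed anti-dihydroxylation.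

Step 10
Reactants: 18 (1S,5S,6R,8aS)-5-[(3R,4S)-3,4,5-trihydroxy-3-methylpentyl]-1,5,6-trimethyl-1,2,3,5,6,7,8,8a-octahydronaphthalene-1-carboxylic acid
Product: 19 (1S,5S,6R,8aS)-5-[(3R,4S)-4,5-bis(acetyloxy)-3-hydroxy-3-methylpentyl]-1,5,6-trimethyl-1,2,3,5,6,7,8,8a-octahydronaphthalene-1-carboxylic acid (CNP0224606.1)
Conditions: Ac2O (2.5 equiv), pyridine, CH2Cl2, 0 °C to rt; aq. NaHCO3, then acidify to pH 3
Reagents that add atoms: acetic anhydride, CC(=O)OC(C)=O
Why: Pyridine-mediated O-acetylation esterifies the primary and secondary hydroxyls only, the tertiary C13 hydroxyl being too hindered without an acyl-transfer catalyst and the acid being returned free by the bicarbonate work-up.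

**Compound list**
1 | but-3-yn-1-ol | C#CCCO | starting material
2 | but-3-yn-1-yl trifluoromethanesulfonate | C#CCCOS(=O)(=O)C(F)(F)F | intermediate
3 | 2-methylcyclohex-2-en-1-one | CC1=CCCCC1=O | starting material
4 | dimethylaluminium (3R)-2,3-dimethylcyclohex-1-en-1-olate | C[Al](C)OC1=C(C)[C@H](C)CCC1 | intermediate (not isolated)
5 | trimethyl{[(3R)-2,3-dimethylcyclohex-1-en-1-yl]oxy}silane | C[Si](C)(C)OC1=C(C)[C@H](C)CCC1 | intermediate
6 | lithium (3R)-2,3-dimethylcyclohex-1-en-1-olate | [Li]OC1=C(C)[C@H](C)CCC1 | intermediate (not isolated)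
7 | (2S,3R)-2-(but-3-yn-1-yl)-2,3-dimethylcyclohexan-1-one | C#CCC[C@]1(C)C(=O)CCC[C@H]1C | intermediate
8 | potassium (5R,6S)-6-(but-3-yn-1-yl)-5,6-dimethylcyclohex-1-en-1-olate | C#CCC[C@]1(C)C(O[K])=CCC[C@H]1C | intermediate (not isolated)
9 | (5R,6S)-6-(but-3-yn-1-yl)-5,6-dimethylcyclohex-1-en-1-yl trifluoromethanesulfonate | C#CCC[C@]1(C)C(OS(=O)(=O)C(F)(F)F)=CCC[C@H]1C | intermediate
10 | (5R,6S)-6-(but-3-yn-1-yl)-1-ethenyl-5,6-dimethylcyclohex-1-ene | C#CCC[C@]1(C)C(C=C)=CCC[C@H]1C | intermediate
11 | methacrolein (2-methylprop-2-enal) | CC(=C)C=O | starting material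
12 | (1S,5S,6R,8aS)-5-(but-3-yn-1-yl)-1,5,6-trimethyl-1,2,3,5,6,7,8,8a-octahydronaphthalene-1-carbaldehyde | C#CCC[C@]1(C)C2=CCC[C@](C)(C=O)[C@H]2CC[C@H]1C | intermediate
13 | (1S,5S,6R,8aS)-5-(but-3-yn-1-yl)-1,5,6-trimethyl-1,2,3,5,6,7,8,8a-octahydronaphthalene-1-carboxylic acid | C#CCC[C@]1(C)C2=CCC[C@](C)(C(=O)O)[C@H]2CC[C@H]1C | intermediate
14 | dimethylaluminium (1S,5S,6R,8aS)-5-[(3E)-4-(dimethylalumanyl)-3-methylbut-3-en-1-yl]-1,5,6-trimethyl-1,2,3,5,6,7,8,8a-octahydronaphthalene-1-carboxylate | C[Al](C)/C=C(\C)CC[C@]1(C)C2=CCC[C@](C)(C(=O)O[Al](C)C)[C@H]2CC[C@H]1C | intermediate (not isolated)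
15 | dimethylaluminium (1S,5S,6R,8aS)-5-{(3E)-5-[(dimethylalumanyl)oxy]-3-methylpent-3-en-1-yl}-1,5,6-trimethyl-1,2,3,5,6,7,8,8a-octahydronaphthalene-1-carboxylate | C[Al](C)OC/C=C(\C)CC[C@]1(C)C2=CCC[C@](C)(C(=O)O[Al](C)C)[C@H]2CC[C@H]1C | intermediate (not isolated)
16 | (1S,5S,6R,8aS)-5-[(3E)-5-hydroxy-3-methylpent-3-en-1-yl]-1,5,6-trimethyl-1,2,3,5,6,7,8,8a-octahydronaphthalene-1-carboxylic acid | OC/C=C(\C)CC[C@]1(C)C2=CCC[C@](C)(C(=O)O)[C@H]2CC[C@H]1C | intermediate
17 | (1S,5S,6R,8aS)-5-{2-[(2S,3S)-3-(hydroxymethyl)-2-methyloxiran-2-yl]ethyl}-1,5,6-trimethyl-1,2,3,5,6,7,8,8a-octahydronaphthalene-1-carboxylic acid | OC[C@@H]3O[C@@]3(C)CC[C@]1(C)C2=CCC[C@](C)(C(=O)O)[C@H]2CC[C@H]1C | intermediate (not isolated)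
18 | (1S,5S,6R,8aS)-5-[(3R,4S)-3,4,5-trihydroxy-3-methylpentyl]-1,5,6-trimethyl-1,2,3,5,6,7,8,8a-octahydronaphthalene-1-carboxylic acid | OC[C@H](O)[C@](C)(O)CC[C@]1(C)C2=CCC[C@](C)(C(=O)O)[C@H]2CC[C@H]1C | intermediate
19 | (1S,5S,6R,8aS)-5-[(3R,4S)-4,5-bis(acetyloxy)-3-hydroxy-3-methylpentyl]-1,5,6-trimethyl-1,2,3,5,6,7,8,8a-octahydronaphthalene-1-carboxylic acid (CNP0224606.1) | CC(=O)OC[C@H](OC(C)=O)[C@](C)(O)CC[C@]1(C)C2=CCC[C@](C)(C(=O)O)[C@H]2CC[C@H]1C | target

**Step count and risks**

Total step count: 10. Longest linear sequence: 9 steps (steps 2–10 from 3; the branch from 1 through step 1 and steps 3–10 is also 9).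

Three steps most likely to fail:

Step 9 (the proposed tandem epoxidation and hydrolysis). The epoxide may open slowly or with poor regio- or stereocontrol, or the free acid may inhibit the tungsten catalyst. The fallback uses known chemistry, sets out from 16 and comes back at 18. 16 is epoxidised with the dioxirane generated from the L-fructose-derived (ent-Shi) ketone and KHSO5 (as the triple salt 2KHSO5·KHSO4·K2SO4) with K2CO3 and Bu4NHSO4 in MeCN–dimethoxymethane–aqueous buffer at pH 10.5 and 0 °C, conditions under which the carboxylate is inert; this gives epoxy alcohol 17, now isolated. Dilute HClO4 in THF–H2O at 0 °C then opens 17 at the tertiary C13 with inversion to give 18. This replaces metal-directed catalysis by reagent-controlled dioxirane epoxidation and Brønsted-acid hydrolysis; it makes no new compound (F0).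

Step 6 (face and exo control in the cycloaddition). The oxazaborolidinium catalyst may fail to override the diene's own face preference, or the hindered diene may be too slow. The fallback sets out from 10 and comes back at 13. Methacrylic acid itself is used as dienophile, bound covalently as a chiral (acyloxy)borane prepared from BH3·THF and a mono-acylated tartaric acid (antipode chosen for the same Re-face attack) in CH2Cl2 at −78 °C; aqueous work-up releases acid 13 directly. This changes the dienophile, the mode of activation and the chiral controller, and removes step 7; it makes no new compound (F0).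

Step 3 (quaternary alkylation with the homopropargylic triflate). O-alkylation or elimination of 2 may dominate. The fallback sets out from 5 and comes back at 7. The lithium enolate 6 from 5 and MeLi is trapped with allyl iodide (THF, −78 to 0 °C), a well-behaved allylation with the same anti selectivity, to give (2S,3R)-2,3-dimethyl-2-(prop-2-en-1-yl)cyclohexan-1-one F1. Hydroboration with 9-BBN followed by NaOH/H2O2 gives (2S,3R)-2-(3-hydroxypropyl)-2,3-dimethylcyclohexan-1-one F2. Dess–Martin oxidation gives 3-[(1S,2R)-1,2-dimethyl-6-oxocyclohexyl]propanal F3. Ohira–Bestmann homologation with dimethyl (1-diazo-2-oxopropyl)phosphonate, K2CO3 and MeOH converts the aldehyde into the terminal alkyne and returns ketone 7.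

Further compounds
F1 | step 3 | (2S,3R)-2,3-dimethyl-2-(prop-2-en-1-yl)cyclohexan-1-one | C=CC[C@]1(C)C(=O)CCC[C@H]1C
F2 | step 3 | (2S,3R)-2-(3-hydroxypropyl)-2,3-dimethylcyclohexan-1-one | OCCC[C@]1(C)C(=O)CCC[C@H]1C
F3 | step 3 | 3-[(1S,2R)-1,2-dimethyl-6-oxocyclohexyl]propanal | O=CCC[C@]1(C)C(=O)CCC[C@H]1C
F0 | step 6 | none | none
F0 | step 9 | none | none
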